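## The problem

The target 25 is a melampolide-type germacranolide. It has a ten-membered carbocycle C1–C10 with a trans-fused α-methylene-γ-lactone across C6–C7 (O6–C12, C11=C13), a methacrylate on O8, a methyl ester (C14) on C10 and a methyl group (C15) on C4. The ring holds two trisubstituted alkenes in a 1,5-relationship: C4=C5 is ring-trans (E), and C1=C10 is ring-cis (E by the sequence rule only because C14 outranks C9). A synthesis must therefore reach a medium ring and fix both geometries. The only stereocentres are the contiguous C6, C7 and C8 (all R). O6 is trans and O8 is cis to the C7–C11 bond, and C7, a carbon-substituted centre between two oxygenated carbons, is the hard one to set. Once this triad sits on a six-membered ring it can lock that ring in one chair, and so control any temporary stereocentre and, through it, the alkene geometry. The α-methylene lactone and the methacrylate are Michael acceptors that do not survive strong base, nucleophiles, light or prolonged heat. The 1,5-diene can undergo Cope rearrangement on heating and transannular cyclisation in acid, and a free O8–H invites translactonisation, so these groups must come last. The enabling feature is that C10=C1–C2–C3–C4=C5 is the diene released when the cyclobutane C1–C4–C5–C10 of a bicyclo[2.2.0]hexane is cleaved across C1–C4 and C5–C10. C1–C4 with C15 is 1-methylcyclobutene, and C5–C10 with C14, O6 and O8 is the ring of shikimic acid (C10, C5, C6, C7, C8, C9 = shikimate C1–C6).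

## Retrosynthesis

**End game.** The two acrylate units are removed first. Cutting the O8–acyl bond of 25 gives alcohol 23 and methacrylic anhydride 24. Cutting O8–Si leads back to silyl ether 22, and removing C13 from C11 leads to the saturated lactone 19 by way of Mannich base 20. These cuts come before any skeletal cut because both acrylates would interfere with light, heat and enolates. Forward, this asks only for a lactone enolate aminomethylation, a buffered desilylation and an acylation.

**Ring expansion.** In 19 the bonds C1–C4 and C5–C10 are re-formed in the retrosynthetic sense, giving tricycle 18, and forward they are cut by heat. This double cut is preferred to opening the ten-membered ring at one bond, which would leave a macrocyclisation with both alkene geometries and entropy against it. The precursor 18 has an ordinary cyclohexane (ring A, C5–C10) and no alkene. The forward step must break the two bonds in the right order of conformations, because the chair of the intermediate 1,4-diyl decides which alkene becomes trans, and it must stop before the product diene rearranges further.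

**Key cut.** Tricycle 18 is cut at C4–C5 and C1–C10 into lactone enoate 15 and 1-methylcyclobutene 17. No other [2+2] cut of this cyclobutane is productive, since the other pair of bonds is the one broken thermally. 15 carries all three stereocentres and every heteroatom except the methacrylate; 17 is a C5 hydrocarbon. The forward photocycloaddition must be head-to-tail (C4 to C5) and cis at C5–C10. It must also occur on the α face, the face of O6. The four new centres do vanish later, but with ring A locked by the trans-lactone only the α adduct can reach the diyl chair that gives the target geometry.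

**Lactone relay.** The lactone of 15 is cut at O6–C12 to the hydroxy Weinreb amide that is unmasked from 14. 14 comes from 13 by O8 silylation, and 13 from the cis-fused 8,12-lactone 12 by aminolysis. The detour is accepted because carbon can be delivered to C7 with the required configuration only from O8, which first gives the cis lactone on O8. The relay needs O6 and O8 to be told apart, hence the triethylsilyl group of 12 (from 11).

**C7–C11 bond.** In 11 (after loss of the extra ester of 10) the C7–C11 bond is cut. Forward, a malonate tethered on O8 displaces the C7 oxygen of cyclic sulfate 8 with inversion. An intermolecular nucleophile would attack the allylic C6 of the same sulfate or of an epoxide. A C7 triflate would first require O6 and O7 of a cis diol to be differentiated. The cyclic sulfate activates O7 while masking O6, and the tether can reach only C7.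

**Starting materials.** 8 comes from diol 6, 6 from acetonide 5, and 5 from alcohol 3 and methyl malonyl chloride 4. 3 is the acetonide of methyl shikimate 2, made from (−)-shikimic acid 1. 17 is the endocyclic isomer of commercial methylenecyclobutane 16.

## Roads not taken

**Alternative 1:** The cut is the C2–C3 bond, with the temporary C5–C10 bond again broken forward. The potassium alkoxide of the lactone-locked divinyl carbinol A1 would undergo an anionic oxy-Cope shift, and the C10 enolate would be trapped with PhNTf2 as the enol triflate A2. Palladium-catalysed methoxycarbonylation (Pd(OAc)2, CO, MeOH) would then add C14.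
- Merits: the shift runs at or below room temperature and is irreversible, so the diene never meets the conditions for a Cope back-reaction. Its chair transition state makes the alkene geometry more predictable than a 190 °C cycloreversion. In these two respects it is better than the chosen plan.
- Weak points: C10 must be a carbinol carbon, so the carboxyl carbon of shikimic acid cannot be used and C14 costs extra steps. A1 needs C5 and C10 set cis and on the α face, for the same chair reason as in the chosen plan. Its preparation means a vinyl addition at a carbonyl flanked by an epimerisable C5, with O8 β to that carbonyl, an arrangement prone to elimination. KH must also spare an enolisable lactone.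
- Comparison: the chosen plan sets against the milder ring expansion a C14 that is present from the start, all three stereocentres from the chiral pool, and two steps from 15 to the ten-membered ring.

**Alternative 2:** The cuts are C5–C6 and O6–C12. CrCl2 with catalytic NiCl2 would turn the vinyl iodide of the open-chain aldehyde A3 into a vinylchromium species that adds to the C6 aldehyde and closes the ring. The alkoxide would then lactonise to A4, which is the same compound as 19.
- Merits: both alkene geometries are fixed in the open chain before ring closure, which is clearly better than making them in the ring-forming step. The coupling tolerates esters and needs neither light nor heat.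
- Weak points: C6 is created during a ten-membered ring closure, with no reliable model for its configuration relative to C7, and the wrong epimer gives a cis lactone. The closure needs high dilution and a large excess of divalent chromium. A3 is a long linear chain whose C7 and C8 centres must be made by asymmetric synthesis, with C7 epimerisable next to the aldehyde.
- Comparison: the chosen plan takes C6 from shikimic acid and expands a six-membered ring, avoiding macrocyclisation. It gives up the certainty about alkene geometry.

**Alternative 3:** The cut is C8–C9, with C1=C10 formed in the same step. Under blue light, Ir[dF(CF3)ppy]2(dtbbpy)PF6 would decarboxylate the α-keto acid A5 to a C8 acyl radical. This adds to C9 of the acrylate, and reduction of the C10 radical with loss of acetate from C1 gives the 8-oxo dienoate A6.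
- Merits: the conditions are the mildest of all, the ring and the conjugated alkene form in one step, and A5 is assembled convergently.
- Weak points: a ten-membered radical closure competes with reduction and intermolecular addition. The C1=C10 geometry is set by an elimination inside a strained ring. A6 then needs a face-selective ketone reduction to create C8. The C8 ketone also makes H7 acidic with O6 in the β position, so epimerisation at C7 and opening of the lactone are real risks.
- Comparison: the chosen plan never has a carbonyl at C8 and takes C8 from the chiral pool. It is longer before the key step and harsher in its thermal step.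

Key step: step 13

Remark on conventions: atoms are numbered as in the germacrane skeleton throughout. Ring A is the six-membered ring C5–C10 (the shikimate ring), α is the face of O6, and β is the face of C11 and O8. 1-Methylcyclobutene is assumed not to be available in bulk and is made in step 12.

## Route

Step 1
Reactants: 1 (−)-shikimic acid
Product: 2 methyl shikimate
Conditions: MeOH, CSA (cat.), reflux
Reagents that add atoms: methanol, CO
Why: Fischer esterification of the conjugated acid; the three stereocentres are not touched.

Step 2
Reactants: 2 methyl shikimate
Product: 3 methyl 3,4-O-isopropylideneshikimate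
Conditions: 2,2-dimethoxypropane, TsOH·H2O (cat.), acetone, 25 °C
Reagents that add atoms: 2,2-dimethoxypropane, COC(C)(C)OC
Why: Acetal exchange; only the cis diol O6/O7 can close a five-membered acetonide, so the trans-disposed O8–H stays free.

Step 3
Reactants: 3 methyl 3,4-O-isopropylideneshikimate; 4 methyl malonyl chloride
Product: 5 methyl 3,4-O-isopropylidene-5-O-(methoxycarbonylacetyl)shikimate
Conditions: pyridine, DMAP (cat.), CH2Cl2, 0 °C
Reagents that add atoms: none
Why: Acylation of the single free alcohol by an acid chloride; it places C11–C12 on O8, the oxygen on the face to which C11 must be delivered.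

Step 4
Reactants: 5 methyl 3,4-O-isopropylidene-5-O-(methoxycarbonylacetyl)shikimate
Product: 6 methyl 5-O-(methoxycarbonylacetyl)shikimate
Conditions: AcOH–H2O (4:1), 45 °C
Reagents that add atoms: none
Why: Acid hydrolysis of the acetonide; the esters tolerate aqueous acetic acid, and the trans-diequatorial O7/O8 pair disfavours acyl migration.

Step 5
Reactants: 6 methyl 5-O-(methoxycarbonylacetyl)shikimate
Product: 8 3,4-cyclic sulfate of methyl 5-O-(methoxycarbonylacetyl)shikimate, via cyclic sulfite 7 (not isolated)
Conditions: SOCl2, Et3N, CH2Cl2, 0 °C; then RuCl3·xH2O (cat.), NaIO4, MeCN–H2O, 0 °C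
Reagents that add atoms: thionyl chloride, O=S(Cl)Cl; sodium periodate, [Na+].[O-]I(=O)(=O)=O
Why: Standard cyclic sulfate synthesis from a cis diol (sulfite, then ruthenium-catalysed oxidation); it makes O7 a leaving group and masks O6 without having to tell the two apart, and the electron-poor enoate should be inert to the brief oxidation.

Step 6
Reactants: 8 3,4-cyclic sulfate of methyl 5-O-(methoxycarbonylacetyl)shikimate
Product: 10 dimethyl 4-hydroxy-2-oxo-2,3,3a,4,7,7a-hexahydro-1-benzofuran-3,6-dicarboxylate (cis-fused 8,12-lactone), via sulfate monoester sodium salt 9 (not isolated)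
Conditions: NaH (1.0 equiv), THF–DMF (10:1), 0 → 25 °C; then H2SO4 (cat.), H2O (2 equiv), THF, 25 °C
Reagents that add atoms: none
Why: Intramolecular C-alkylation of a malonate by a cyclic sulfate, a 5-exo-tet closure with the enolate double bond outside the forming ring; the tether on O8 can reach only C7 and only anti to the C7–O bond, so C7 is inverted and C11 ends β, cis to O8 and trans to O6. One equivalent of base keeps the product from being deprotonated and displacing the C6 sulfate; the monoester is then hydrolysed with S–O cleavage.

Step 7
Reactants: 10 dimethyl 4-hydroxy-2-oxo-2,3,3a,4,7,7a-hexahydro-1-benzofuran-3,6-dicarboxylate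
Product: 11 methyl (3aS,4R,7aR)-4-hydroxy-2-oxo-2,3,3a,4,7,7a-hexahydro-1-benzofuran-6-carboxylate
Conditions: LiCl, H2O (2 equiv), DMSO, 130 °C
Reagents that add atoms: none
Why: Krapcho dealkoxycarbonylation of the lactone-activated methyl ester; the conjugated C14 ester has no second activating carbonyl and should stay.

Step 8
Reactants: 11 methyl (3aS,4R,7aR)-4-hydroxy-2-oxo-2,3,3a,4,7,7a-hexahydro-1-benzofuran-6-carboxylate
Product: 12 6-O-triethylsilyl ether of 11
Conditions: Et3SiCl, imidazole, DMF, 0 °C
Reagents that add atoms: chlorotriethylsilane, CC[Si](Cl)(CC)CC
Why: Silylation of the only free alcohol; the triethylsilyl group is chosen because it can later be removed in the presence of a tert-butyldimethylsilyl ether.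

Step 9
Reactants: 12 6-O-triethylsilyl ether of 11
Product: 13 methyl 5-hydroxy-4-[2-(methoxy(methyl)amino)-2-oxoethyl]-3-(triethylsilyloxy)cyclohex-1-ene-1-carboxylate
Conditions: MeNHOMe·HCl, AlMe3, CH2Cl2, 0 °C
Reagents that add atoms: N,O-dimethylhydroxylamine hydrochloride, CNOC.Cl
Why: Weinreb aminolysis of a γ-lactone with the aluminium amide; it frees O8–H, and the saturated lactone should react well before the hindered conjugated C14 ester.

Step 10
Reactants: 13 methyl 5-hydroxy-4-[2-(methoxy(methyl)amino)-2-oxoethyl]-3-(triethylsilyloxy)cyclohex-1-ene-1-carboxylate
Product: 14 8-O-tert-butyldimethylsilyl ether of 13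
Conditions: tBuMe2SiOTf, 2,6-lutidine, CH2Cl2, −40 → 0 °C
Reagents that add atoms: tert-butyldimethylsilyl trifluoromethanesulfonate, CC(C)(C)[Si](C)(C)OS(=O)(=O)C(F)(F)F
Why: Silyl triflate silylation of a hindered secondary alcohol, run on crude 13 before it can close back to the cis lactone; it blocks O8 for the rest of the route.

Step 11
Reactants: 14 8-O-tert-butyldimethylsilyl ether of 13
Product: 15 methyl (3aS,4R,7aR)-4-(tert-butyldimethylsilyloxy)-2-oxo-2,3,3a,4,5,7a-hexahydro-1-benzofuran-6-carboxylate (trans-fused 6,12-lactone enoate)
Conditions: AcOH–THF–H2O (3:1:1), 25 °C; then PhMe–AcOH (10:1), 70 °C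
Reagents that add atoms: none
Why: Mild acid removes the triethylsilyl ether selectively, and the freed O6–H lactonises onto the Weinreb amide; O6 is the only free hydroxyl, so the trans lactone is the only one that can form. No stereocentre is touched.

Step 12
Reactants: 16 methylenecyclobutane
Product: 17 1-methylcyclobutene
Conditions: Na on Al2O3 (cat.), neat, 25 °C; fractional distillation
Reagents that add atoms: none
Why: Base-catalysed allylic isomerisation of the exocyclic to the endocyclic alkene; the trisubstituted ring alkene should be the favoured isomer.

Step 13
Reactants: 15 trans-fused 6,12-lactone enoate; 17 1-methylcyclobutene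
Product: 18 cis,anti,cis photoadduct (bicyclo[2.2.0]hexane C1–C2–C3–C4–C5–C10 fused to ring A, new bonds on the α face)
Conditions: hν (300 nm, Pyrex), acetone, 17 (10 equiv), −20 °C
Reagents that add atoms: none
Why: Acetone absorbs the light and passes its triplet energy to the enoate, whose twisted ππ* triplet adds to 17 stepwise through a triplet 1,4-biradical that closes after spin inversion; the closest known reaction type is the sensitised enoate–alkene and enone–cyclobutene [2+2] photocycloaddition. The one ring closed is the four-membered ring C1–C4–C5–C10, formed by an intermolecular two-bond cycloaddition whose second bond closes the ring by radical recombination. Head-to-tail pairing (C4 to C5, C1 to C10) is needed; it should be secured because the β-carbon C5 takes the more substituted alkene carbon as in enone–alkene additions, and because the other pairing would have to join the fully substituted carbons C10 and C4, a closure slow enough for that biradical to revert. C1 and C4 are cis because they come from the cis double bond of a four-membered ring. C5 and C10 are cis because the second bond forms on the face of the first, a trans-fused bicyclo[4.2.0]octane being too strained on a cyclohexene that the trans-lactone clamps in one half-chair. The face is set by the axial C8 silyl ether, which covers the β face at C10, so 17 should add from the α face with its CH2CH2 bridge turned away from ring A. This facial selectivity is what the next step needs, since only the α adduct lets the later 1,4-diyl take the chair with C6 equatorial and C9 axial while ring A keeps its diequatorial lactone. Excess 17 and low temperature favour capture of the short-lived triplet over its decay.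

Step 14
Reactants: 18 cis,anti,cis photoadduct
Product: 19 methyl 8β-(tert-butyldimethylsilyloxy)germacra-1(10),4-dien-12,6α-olid-14-oate (C4=C5 E, C1=C10 ring-cis)
Conditions: PhMe (0.01 M), BHT (cat.), 190 °C, sealed base-washed tube, short heating with recycling of 18
Reagents that add atoms: none
Why: Thermal cycloreversion of a bicyclo[2.2.0]hexane: the strained C1–C4 bond breaks to a cyclohexane-1,4-diyl, which cleaves the ester-weakened C5–C10 bond; this is the thermal half of the known photo-thermal route to cis,trans-cyclodeca-1,5-dienes. With ring A held by the lactone, the α adduct can only give the chair diyl with C6 equatorial and C9 axial, which should lead to E at C4=C5 and the ring-cis alkene at C1=C10. High dilution and short heating should keep 19 from Cope rearrangement to the divinylcyclohexane.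

Step 15
Reactants: 19 ten-membered dienoate lactone
Product: 20 11-(dimethylaminomethyl) derivative of 19
Conditions: LiN(iPr)2 (LDA, 1.1 equiv), THF, −78 °C; then CH2=NMe2+ I−, −78 → 0 °C
Reagents that add atoms: N,N-dimethylmethyleneiminium iodide, C=[N+](C)C.[I-]
Why: Kinetic lactone enolate formation and Mannich reaction with Eschenmoser's salt; the saturated lactone α-CH2 is the fastest proton to remove at −78 °C. The C11 configuration is lost in the next step.

Step 16
Reactants: 20 11-(dimethylaminomethyl) derivative of 19
Product: 22 methyl 8β-(tert-butyldimethylsilyloxy)germacra-1(10),4,11(13)-trien-12,6α-olid-14-oate, via trimethylammonium iodide 21 (not isolated)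
Conditions: MeI, MeOH, 25 °C; then NaHCO3 (aq.), CH2Cl2, 25 °C
Reagents that add atoms: none
Why: Quaternisation and mild base elimination of trimethylamine, the standard two-stage α-methylenation of a γ-lactone; bicarbonate is too weak to touch the esters or the silyl ether.

Step 17
Reactants: 22 silyl-protected α-methylene lactone
Product: 23 methyl 8β-hydroxygermacra-1(10),4,11(13)-trien-12,6α-olid-14-oate
Conditions: HF·pyridine, pyridine, THF, 0 → 25 °C
Reagents that add atoms: none
Why: Fluoride desilylation under buffered, non-basic conditions, so that the freed O8–H neither adds to the methylene lactone nor takes over the lactone carbonyl.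

Step 18
Reactants: 23 methyl 8β-hydroxygermacra-1(10),4,11(13)-trien-12,6α-olid-14-oate; 24 methacrylic anhydride
Product: 25 methyl (6R,7R,8R)-8β-(methacryloyloxy)germacra-1(10),4,11(13)-trien-12,6α-olid-14-oate (target)
Conditions: Et3N, DMAP (cat.), CH2Cl2, 0 °C
Reagents that add atoms: none
Why: DMAP-catalysed acylation of the secondary alcohol with the anhydride; it is fast at 0 °C, which leaves little time for base-induced translactonisation.

## Compound list

1 | (−)-shikimic acid, (3R,4S,5R)-3,4,5-trihydroxycyclohex-1-ene-1-carboxylic acid | OC(=O)C1=C[C@@H](O)[C@@H](O)[C@H](O)C1 | starting material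
2 | methyl shikimate, methyl (3R,4S,5R)-3,4,5-trihydroxycyclohex-1-ene-1-carboxylate | COC(=O)C1=C[C@@H](O)[C@@H](O)[C@H](O)C1 | intermediate
3 | methyl 3,4-O-isopropylideneshikimate (acetonide on the cis diol O6/O7, O8–H free) | COC(=O)C1=C[C@H]2OC(C)(C)O[C@H]2[C@H](O)C1 | intermediate
4 | methyl malonyl chloride, methyl 3-chloro-3-oxopropanoate | COC(=O)CC(=O)Cl | starting material
5 | methyl 3,4-O-isopropylidene-5-O-(methoxycarbonylacetyl)shikimate | COC(=O)C1=C[C@H]2OC(C)(C)O[C@H]2[C@H](OC(=O)CC(=O)OC)C1 | intermediate
6 | methyl 5-O-(methoxycarbonylacetyl)shikimate (cis 3,4-diol free) | COC(=O)C1=C[C@@H](O)[C@@H](O)[C@H](OC(=O)CC(=O)OC)C1 | intermediate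
7 | 3,4-cyclic sulfite of 6 (both epimers at sulfur) | COC(=O)C1=C[C@H]2OS(=O)O[C@H]2[C@H](OC(=O)CC(=O)OC)C1 | intermediate
8 | 3,4-cyclic sulfate of 6 | COC(=O)C1=C[C@H]2OS(=O)(=O)O[C@H]2[C@H](OC(=O)CC(=O)OC)C1 | intermediate
9 | sodium salt of the 6-O-sulfate monoester of 10 (cis-fused 8,12-lactone, C11 epimers) | COC(=O)C1=C[C@@H](OS(=O)(=O)[O-])[C@@H]2C(C(=O)OC)C(=O)O[C@@H]2C1.[Na+] | intermediate
10 | dimethyl 4-hydroxy-2-oxo-2,3,3a,4,7,7a-hexahydro-1-benzofuran-3,6-dicarboxylate (cis-fused 8,12-lactone with C11 and O8 β, O6–H α, C11 epimers) | COC(=O)C1=C[C@@H](O)[C@@H]2C(C(=O)OC)C(=O)O[C@@H]2C1 | intermediate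
11 | methyl (3aS,4R,7aR)-4-hydroxy-2-oxo-2,3,3a,4,7,7a-hexahydro-1-benzofuran-6-carboxylate (cis-fused 8,12-lactone, free 6α-OH) | COC(=O)C1=C[C@@H](O)[C@@H]2CC(=O)O[C@@H]2C1 | intermediate
12 | 6-O-triethylsilyl ether of 11 | COC(=O)C1=C[C@@H](O[Si](CC)(CC)CC)[C@@H]2CC(=O)O[C@@H]2C1 | intermediate
13 | methyl 5-hydroxy-4-[2-(methoxy(methyl)amino)-2-oxoethyl]-3-(triethylsilyloxy)cyclohex-1-ene-1-carboxylate (shikimate numbering; 3-OSi α, 4-CH2 β, 5-OH β) | COC(=O)C1=C[C@@H](O[Si](CC)(CC)CC)[C@H](CC(=O)N(C)OC)[C@H](O)C1 | intermediate
14 | 8-O-tert-butyldimethylsilyl ether of 13 | COC(=O)C1=C[C@@H](O[Si](CC)(CC)CC)[C@H](CC(=O)N(C)OC)[C@H](O[Si](C)(C)C(C)(C)C)C1 | intermediate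
15 | methyl (3aS,4R,7aR)-4-(tert-butyldimethylsilyloxy)-2-oxo-2,3,3a,4,5,7a-hexahydro-1-benzofuran-6-carboxylate (trans-fused 6,12-lactone enoate; 8β-OSi cis to C11) | COC(=O)C1=C[C@H]2OC(=O)C[C@@H]2[C@H](O[Si](C)(C)C(C)(C)C)C1 | intermediate
16 | methylenecyclobutane | C=C1CCC1 | starting material
17 | 1-methylcyclobutene | CC1=CCC1 | intermediate
18 | cis,anti,cis photoadduct: bicyclo[2.2.0]hexane C1–C2–C3–C4(CH3)–C5–C10 fused through C5–C10 to ring A; C4–C5 and C1–C10 bonds α, CO2Me on C10 β, trans-lactone and 8β-OSi unchanged | COC(=O)[C@@]12C[C@@H](O[Si](C)(C)C(C)(C)C)[C@H]3CC(=O)O[C@@H]3[C@@H]1[C@@]1(C)CC[C@@H]21 | intermediate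
19 | methyl 8β-(tert-butyldimethylsilyloxy)germacra-1(10),4-dien-12,6α-olid-14-oate (C4=C5 E, C1=C10 ring-cis) | CC(C)(C)[Si](C)(C)O[C@@H]1C/C(C(=O)OC)=C\CC/C(C)=C/[C@H]2OC(=O)C[C@@H]21 | intermediate
20 | 11-(dimethylaminomethyl) derivative of 19 (C11 epimers) | CC(C)(C)[Si](C)(C)O[C@@H]1C/C(C(=O)OC)=C\CC/C(C)=C/[C@H]2OC(=O)C(CN(C)C)[C@@H]21 | intermediate
21 | trimethylammonium iodide of 20 | CC(C)(C)[Si](C)(C)O[C@@H]1C/C(C(=O)OC)=C\CC/C(C)=C/[C@H]2OC(=O)C(C[N+](C)(C)C)[C@@H]21.[I-] | intermediate
22 | methyl 8β-(tert-butyldimethylsilyloxy)germacra-1(10),4,11(13)-trien-12,6α-olid-14-oate | CC(C)(C)[Si](C)(C)O[C@@H]1C/C(C(=O)OC)=C\CC/C(C)=C/[C@H]2OC(=O)C(=C)[C@@H]21 | intermediate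
23 | methyl 8β-hydroxygermacra-1(10),4,11(13)-trien-12,6α-olid-14-oate | O[C@@H]1C/C(C(=O)OC)=C\CC/C(C)=C/[C@H]2OC(=O)C(=C)[C@@H]21 | intermediate
24 | methacrylic anhydride | CC(=C)C(=O)OC(=O)C(C)=C | starting material
25 | methyl (6R,7R,8R)-8β-(methacryloyloxy)germacra-1(10),4,11(13)-trien-12,6α-olid-14-oate (C4=C5 E, C1=C10 ring-cis) | C=C(C)C(=O)O[C@@H]1C/C(C(=O)OC)=C\CC/C(C)=C/[C@H]2OC(=O)C(=C)[C@@H]21 | target

## Step count and least certain steps

Total: 18 steps. Longest linear sequence: 17 steps (steps 1–11 and 13–18, from 1).

**Step 13 (key step).**
- What may go wrong: unproductive decay of the enoate triplet. Twisting about C5=C10, reversion of the more stabilised biradical (the one that would lead to the head-to-head adduct) and hydrogen transfer from 17 can keep conversion low. The long irradiation then erodes the facial preference on which step 14 depends.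
- Fallback: give the alkene a proven chromophore.
  - It sets out from 15. Allylic oxidation at C9, the only allylic CH2 (CrO3, 3,5-dimethylpyrazole, CH2Cl2, −20 °C), should give the 9-oxo enone F1, a 2-carbomethoxycyclohexenone.
  - Direct irradiation of F1 at 350 nm with 17 is an ordinary enone–alkene photocycloaddition. C5 is its β-carbon, so the head-to-tail sense is the same, and it should give the 9-oxo adduct F2.
  - The ketone is removed through the dithiolane F3 (ethane-1,2-dithiol, BF3·OEt2), which Raney nickel in EtOH should reduce to 18, where the route is rejoined.

**Step 6.**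
- What may go wrong: O-alkylation in place of C-alkylation. The ester of 8 prefers the conformation that holds its carbonyl oxygen, not C11, over C7, so the enolate oxygen can close a dioxolane-type ketene acetal. A second deprotonation would also let C11 displace the C6 sulfate.
- Fallback: intermolecular delivery of the malonate.
  - It sets out from 2. tBuMe2SiCl and imidazole should silylate O6 and O8 and leave the flanked O7–H, giving methyl 3,5-bis-O-(tert-butyldimethylsilyl)shikimate F4.
  - Tf2O and pyridine give the C7 triflate F5.
  - NaCH(CO2Me)2 in THF–DMF should displace it with inversion to the malonate F6.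
  - LiCl in wet DMSO gives the monoester F7.
  - CSA in MeOH should remove the less hindered allylic O6 silyl group and close the trans lactone, rejoining the route at 15.
  - This path is shorter, but substitution at a carbon flanked by two silyloxy groups competes with elimination, which is why it is held in reserve.

**Step 14.**
- What may go wrong: loss of geometric control at C1=C10. The diyl may collapse before it settles in the chair, the ester-weakened C5–C10 bond may break first, or trans-fused adduct carried over from step 13 may open to the ring-trans isomer. Longer heating also starts the Cope rearrangement.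
- Fallback: correct the geometry after the ring opening instead of in it.
  - It sets out from 18. If heating gives the 1(10) ring-trans isomer F8, reversible conjugate addition of thiolate (PhSH, cat. PhSNa, THF, 25 °C) should equilibrate the enoate.
  - The ring-cis isomer has the ester cis to H1, the arrangement preferred by trisubstituted enoates, so the equilibrium should lead to 19.
  - The C4=C5 geometry cannot be mended this way and rests on the facial selectivity of step 13.

**Step 15.**
- What may go wrong: attack on the conjugated ester instead of clean enolate formation. This could be transannular Michael addition of C11 to C1 through a six-membered transition state, or deprotonation at C2 or C9.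
- Fallback: do the enolate chemistry before the ring is opened.
  - It sets out from 18, whose lactone is the only enolisable carbonyl and which has no acceptor.
  - LDA and Eschenmoser's salt should give the Mannich base F9, MeI the ammonium iodide F10, and aqueous NaHCO3 the α-methylene lactone F11.
  - Heating F11 as in step 14, at high dilution with BHT, should open it directly to 22. α-Methylene lactones are known to survive Cope-type thermolysis of germacranolides.

## Further compounds

F1 | step 13 | 9-oxo derivative of 15 (2-carbomethoxycyclohexenone) | COC(=O)C1=C[C@H]2OC(=O)C[C@@H]2[C@H](O[Si](C)(C)C(C)(C)C)C1=O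
F2 | step 13 | 9-oxo derivative of photoadduct 18 | COC(=O)[C@@]12C(=O)[C@@H](O[Si](C)(C)C(C)(C)C)[C@H]3CC(=O)O[C@@H]3[C@@H]1[C@@]1(C)CC[C@@H]21
F3 | step 13 | 9,9-(ethane-1,2-diyldithio) ketal of F2 | COC(=O)[C@@]12C3(SCCS3)[C@@H](O[Si](C)(C)C(C)(C)C)[C@H]3CC(=O)O[C@@H]3[C@@H]1[C@@]1(C)CC[C@@H]21
F4 | step 6 | methyl 3,5-bis-O-(tert-butyldimethylsilyl)shikimate | COC(=O)C1=C[C@@H](O[Si](C)(C)C(C)(C)C)[C@@H](O)[C@H](O[Si](C)(C)C(C)(C)C)C1
F5 | step 6 | 4-O-trifluoromethanesulfonate of F4 | COC(=O)C1=C[C@@H](O[Si](C)(C)C(C)(C)C)[C@@H](OS(=O)(=O)C(F)(F)F)[C@H](O[Si](C)(C)C(C)(C)C)C1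
F6 | step 6 | dimethyl malonate adduct with inverted C7 (C11 β), O6 and O8 silyl ethers | COC(=O)C1=C[C@@H](O[Si](C)(C)C(C)(C)C)[C@H](C(C(=O)OC)C(=O)OC)[C@H](O[Si](C)(C)C(C)(C)C)C1
F7 | step 6 | C7 methoxycarbonylmethyl compound after dealkoxycarbonylation of F6 | COC(=O)C1=C[C@@H](O[Si](C)(C)C(C)(C)C)[C@H](CC(=O)OC)[C@H](O[Si](C)(C)C(C)(C)C)C1
F8 | step 14 | 1(10) ring-trans isomer of 19 | CC(C)(C)[Si](C)(C)O[C@@H]1C/C(C(=O)OC)=C/CC/C(C)=C/[C@H]2OC(=O)C[C@@H]21
F9 | step 15 | 11-(dimethylaminomethyl) derivative of 18 (C11 epimers) | COC(=O)[C@@]12C[C@@H](O[Si](C)(C)C(C)(C)C)[C@H]3C(CN(C)C)C(=O)O[C@@H]3[C@@H]1[C@@]1(C)CC[C@@H]21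
F10 | step 15 | trimethylammonium iodide of F9 | COC(=O)[C@@]12C[C@@H](O[Si](C)(C)C(C)(C)C)[C@H]3C(C[N+](C)(C)C)C(=O)O[C@@H]3[C@@H]1[C@@]1(C)CC[C@@H]21.[I-]
F11 | step 15 | 11(13)-methylene derivative of 18 | COC(=O)[C@@]12C[C@@H](O[Si](C)(C)C(C)(C)C)[C@H]3C(=C)C(=O)O[C@@H]3[C@@H]1[C@@]1(C)CC[C@@H]21
A1 | alternative 1 | lactone-locked cis-1-vinyl-2-isopropenylcyclohexanol, O8 p-methoxybenzyl ether (vinyl and isopropenyl α) | O[C@@]1(C=C)C[C@@H](OCc2ccc(OC)cc2)[C@H]2CC(=O)O[C@@H]2[C@@H]1C(C)=C
A2 | alternative 1 | ten-membered 1(10)-enol triflate with E-4,5-alkene and trans-lactone, O8 p-methoxybenzyl ether | COc1ccc(CO[C@@H]2C/C(OS(=O)(=O)C(F)(F)F)=C\CC/C(C)=C/[C@H]3OC(=O)C[C@@H]32)cc1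
A3 | alternative 2 | open-chain C5 E-vinyl iodide with C6 aldehyde, C1=C10 enoate, O8 silyl ether and C12 methyl ester | I/C=C(C)/CC/C=C(C(=O)OC)\C[C@@H](O[Si](C)(C)C(C)(C)C)[C@@H](CC(=O)OC)C=O
A4 | alternative 2 | ten-membered dienoate trans-lactone, O8 tert-butyldimethylsilyl ether (identical with 19) | CC(C)(C)[Si](C)(C)O[C@@H]1C/C(C(=O)OC)=C\CC/C(C)=C/[C@H]2OC(=O)C[C@@H]21
A5 | alternative 3 | C8 α-keto acid on the trans-lactone with the C1 Baylis–Hillman acetate and C9=C10 acrylate (C1 epimers) | OC(=O)C(=O)[C@H]1CC(=O)O[C@@H]1/C=C(\C)CCC(OC(C)=O)C(=C)C(=O)OC
A6 | alternative 3 | 8-oxo ten-membered dienoate trans-lactone | O=C1C/C(C(=O)OC)=C\CC/C(C)=C/[C@H]2OC(=O)C[C@@H]21
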